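## The problem

Compound 18 is a ten-membered carbocycle, numbered here C1H=C2H–C3H=C4(C18O2H)–C5(=C19H2)–C6H2–C7H2–C8H(C17O2H)–C9(CH3)(C11H2–C12(=O)–3-furyl)–C10H2. A cross-conjugated triene acid with both ring double bonds cis lies opposite two adjacent stereocentres. A ring of this size resists direct closure (entropy, transannular strain), and the cis,cis-diene would have to be made with its geometry before or during the closure. The stereocentres are the tertiary C8 (R) and the quaternary C9 (S); the C17 carboxyl is cis to the C9 methyl and trans to the ketone arm. C9 carries a methyl and a CH2 group of similar size and cannot steer a later reaction at C8, whereas a substituent on C8 can send an addition to C9 to the opposite face while both atoms sit in a six-membered ring; the absolute configuration must come from outside. The limits are set by the 3-acylfuran (acid, oxidants), the triene with its exocyclic methylene (protic acid, heat), the C8 hydrogen (base), the 1,5-relation of C17 and C12 (retro-Michael cleavage of C8–C9 under forcing base), and two carboxyls that must stay distinct from the C12 acyl group until the furan is attached. The enabling feature is that C5–C10 with C17 and the C9 methyl form the ring of Hagemann's ester after a conjugate addition to C9, while C1–C4 with C18 are the diene carbons of a 2-pyranone-3-carboxylate. Only the C5–C10 bond of the six-membered ring has to break, and C5, which ends next to the ester-bearing C4, can carry the oxygen that pays for this cleavage by becoming part of a β-keto ester enolate.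

## Retrosynthesis

**18 from 17.** The two O-alkyl bonds of the C17 ethyl and C18 methyl esters are cut last. These esters are the ones already present in the commercial ring precursors 3 and 6, so masking the acids costs no step, and free acids would interfere with the organometallic and Lewis-acid steps before. The forward reaction is a hydrolysis that must spare C8 and the furyl ketone.

**17 from 12 and 13.** The C12–furyl bond is cut. The acylfuran could instead come in with the nucleophile that builds C9–C11, but a second ketone would then compete with C5 in the methylenation and the furan would have to survive the cycloaddition. A carboxyl at C12 is the inert placeholder, and acid 12 plus 3-bromofuran 13 are both simpler than 17. The forward step needs an acylation that tolerates two esters and the triene, which a palladium-catalysed acid chloride–organozinc coupling does.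

**12 from 10, and 10 from 9.** Acid 12 is unmasked from tert-butyl ester 10, which is orthogonal to the methyl and ethyl esters and hindered enough to stay out of the key step. The C5=C19 bond of 10 is cut back to ketone 9. The C5 oxygen is what the ring expansion leaves behind, C5 is the only ketone at that stage, and methylenating at once removes the electrophilic alkylidene β-keto ester unit. The forward reaction must be non-basic, because of C8 and the acidic dienone.

**9 from 5 and 6.** Retrosynthetically the C5–C10 bond is re-formed and C10–C1 and C5–C4 are cut, with CO2 returned to the four-carbon unit. Against every cut that closes the ten-membered ring (see the roads not taken), this one makes the ring by cleaving a bond of a fused bicycle, so there is no medium-ring closure, and the cis,cis geometry follows from orbital symmetry and the ring constraint. The precursors are a cyclohexene enol silane 5 and the commercial pyranone 6. The forward reaction asks for polarity-controlled regiochemistry, a hindered cycloaddition at C10, and ring opening faster than aromatisation.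

**5 from 4, 4 from 3 and 2, 2 from 1.** The C9–C11 bond is cut to Hagemann's ester 3 and silyl ketene acetal 2, made from tert-butyl acetate 1. A Mukaiyama–Michael addition gives the enol silane towards C10 directly; enolisation of the corresponding ketone would go towards C6 instead. The C8 ester directs the nucleophile to the opposite face, which sets the relative configuration. The absolute configuration is a separate matter:

- Compound 3 is racemic and its C8 hydrogen is labile.
- A catalyst-controlled version would have to select one enantiomer of an equilibrating enone while building a quaternary centre.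
- The silyl Lewis acids that effect the addition turn the enone into its achiral dienol silane as soon as a base is present to racemise it.

The absolute configuration is therefore taken from a resolution of 4 to 5, placed directly after the addition where material is cheapest.

## Roads not taken

**Alternative 1:** The cut is C8–C9. The ring carboxyl C17 is tied through oxygen to C12 in the fourteen-membered allylic lactone A1. Enolisation and O-silylation of A1, then Ireland–Claisen rearrangement, would form C8–C9, contract the ring to the ten-membered acid A2, free C17 and leave C11=C12 as a furyl-conjugated alkene.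
- Merits: both stereocentres are made in the ring-forming step with chirality transfer from the C12 carbinol, which a standard asymmetric ketone reduction can set. Here this road is better than the chosen one, which gives up half the material in a resolution. A fourteen-membered lactonisation is also easier than any ten-membered carbocyclisation.
- Weak points: A1 must already contain the cis,cis-diene, the exocyclic methylene and C18, so the sensitive triene is built early and carried through strong-base enolisation. The C8/C9 outcome depends on ketene acetal geometry and on a chair or boat transition state inside a macrocycle, which is hard to predict. A2 still needs a regioselective oxidation of C11=C12 to the C12 ketone beside three other alkenes, and two oxidations at C18 next to a furan.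
- Comparison: the chosen plan sets against the better absolute stereocontrol a route of eight steps from commercial rings in which the triene appears only after the ring is formed.

**Alternative 2:** The cuts are C3=C4 and C5=C19. Acyclic enyne A3, with a terminal (Z)-diene and a C4≡C5 alkyne, would undergo endo ring-closing enyne metathesis with a ruthenium alkylidene catalyst under ethylene A5, giving triene A4.
- Merits: the ring-closing reaction belongs to a known catalytic class, the methylene arrives in the same step and the furyl ketone is already in place. In precedent for the key step and in steps after it, this road is better.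
- Weak points: an endo closure to a ten-membered ring competes with cross-metathesis of the alkyne with A5 and with truncation of the conjugated diene. The geometry of the new C3=C4 bond is not controlled. C8 and C9 must be built on an open chain, which is harder than on a six-membered ring and needs its own source of absolute configuration. C18 still has to be oxidised twice beside the furan.
- Comparison: the chosen plan sets against the better precedent a ring made by cleavage, with no entropic cost, and a diene geometry fixed by the mechanism.

**Alternative 3:** Eight-membered allyl β-keto ester A6 would add through C2 to methyl propiolate A7, the vinyl anion would close on the C5 ketone, and retro-aldol cleavage of C2–C5 would give the ten-membered 2-carbomethoxy enone A8.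
- Merits: this two-carbon ring expansion of cyclic β-keto esters with acetylenic esters is known chemistry under mild base, and it delivers the C5 ketone, the C4 ester and C3=C4 directly. In precedent for the ring-expanding event it is better than the chosen plan.
- Weak points: A6 is itself a medium ring carrying C8 and C9 and must be made first. A8 lacks the C1=C2 bond and carries an extra ester on C2, so a decarboxylative dehydrogenation with uncertain regiochemistry and geometry is needed before the same end game.
- Comparison: the chosen plan sets against the precedent the insertion of all four carbons and both cis double bonds in one operation, starting from a commercial six-membered ring.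

Key step: step 4

Assumption: Hagemann's ester 3 is used as the commercial racemate with a labile C8 hydrogen; the locants C1–C12 and C17–C19 defined above are kept for all intermediates, and "cis" for a ring double bond refers to the ring path (C1=C2 is Z, C3=C4 is E by the sequence rules).

## Route

Step 1
Reactants: 1 tert-butyl acetate
Product: 2 tert-butyl[(1-tert-butoxyethenyl)oxy]dimethylsilane
Conditions: LiN(i-Pr)2, THF, −78 °C; TBSCl, HMPA, −78 °C → rt
Reagents that add atoms: tert-butyl(chloro)dimethylsilane, CC(C)(C)[Si](C)(C)Cl
Why: O-silylation of a lithium ester enolate in the presence of HMPA is the standard preparation of silyl ketene acetals; the distilled product is used directly.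

Step 2
Reactants: 3 Hagemann's ester (ethyl 2-methyl-4-oxocyclohex-2-ene-1-carboxylate, racemic); 2 tert-butyl[(1-tert-butoxyethenyl)oxy]dimethylsilane
Product: 4 racemic ethyl (1R*,2R*)-2-(2-tert-butoxy-2-oxoethyl)-4-[(tert-butyldimethylsilyl)oxy]-2-methylcyclohex-3-ene-1-carboxylate
Conditions: Tf2NH (5 mol %), CH2Cl2, −78 → −40 °C; Et3N quench
Reagents that add atoms: none
Why: Mukaiyama–Michael addition under silyl Lewis acid catalysis, with transfer of the silyl group to the enolate oxygen, should give the C5=C10 enol silane regiospecifically. The C8 ester sits pseudoaxial to avoid A(1,2) strain with the C9 methyl, so axial attack at C9 comes from the opposite face and places the new CH2CO2t-Bu arm trans to the ester (methyl cis to it). No base is present, so C8 is not equilibrated during the addition.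

Step 3
Reactants: 4 racemic ethyl (1R*,2R*)-2-(2-tert-butoxy-2-oxoethyl)-4-[(tert-butyldimethylsilyl)oxy]-2-methylcyclohex-3-ene-1-carboxylate
Product: 5 ethyl (1R,2R)-2-(2-tert-butoxy-2-oxoethyl)-4-[(tert-butyldimethylsilyl)oxy]-2-methylcyclohex-3-ene-1-carboxylate
Conditions: preparative SFC, amylose tris(3,5-dimethylphenylcarbamate) phase, CO2/i-PrOH, 0.1% Et3N
Reagents that add atoms: none
Why: Chromatographic resolution of enantiomers on a chiral stationary phase, placed here because C8 becomes configurationally stable only once the enone is consumed. The absolute configuration of the collected enantiomer is to be assigned by anomalous-dispersion crystallography of a later crystalline intermediate.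

Step 4
Reactants: 5 ethyl (1R,2R)-2-(2-tert-butoxy-2-oxoethyl)-4-[(tert-butyldimethylsilyl)oxy]-2-methylcyclohex-3-ene-1-carboxylate; 6 methyl 2-oxo-2H-pyran-3-carboxylate
Product: 9 ethyl (1Z,3E,8R,9S)-9-(2-tert-butoxy-2-oxoethyl)-4-(methoxycarbonyl)-9-methyl-5-oxocyclodeca-1,3-diene-8-carboxylate, via bridged lactone cycloadduct 7 (not isolated), via cis-fused silyloxy diene 8 (not isolated)
Conditions: 2,6-di-tert-butyl-4-methylpyridine (0.1 equiv), toluene, 110 °C (−CO2); then (Me2N)3S+ Me3SiF2− (TASF), THF/DMF, 0 °C → rt; AcOH; Et3N (cat.), CH2Cl2, rt
Reagents that add atoms: none
Why: Proposed new method: the electron-rich enol silane 5 and the electron-poor pyranone 6 should combine in an inverse-electron-demand [4+2] cycloaddition, polarity placing the nucleophilic C10 on the pyranone carbon next to the ring oxygen (C1) and C5 on the ester-bearing carbon (C4); the closest known reaction type is the Diels–Alder reaction of this pyranone with enol ethers, ketene acetals and enamines followed by loss of CO2. The temporary six-membered ring C1–C2–C3–C4–C5–C10 closes suprafacially on the ring-(Z) enol ether, so that 7 and, after retro-[4+2] loss of CO2, diene 8 are cis-fused whichever face is attacked. Fluoride then frees the tertiary C5 alkoxide, which should open by a thermally allowed disrotatory 6π process, in effect a doubly vinylogous retro-aldol cleavage of C5–C10; this part has no precedent, the nearest known cases being the retro-aldol opening of cyclobutene alkoxides in two-carbon ring expansions and other oxy-anion-accelerated pericyclic reactions. The ten-membered ring thus arises by bond cleavage and not by closure, and the driving force is the exchange of a tertiary alkoxide for an anion delocalised over the C5 carbonyl, the C18 ester and the diene. Disrotatory opening of a cis-fused ring can only give the coiled all-cis trienolate, so protonation at C10 leaves both ring double bonds cis; no new stereocentre survives, because C5 and C10 return to carbonyl carbon and CH2, and C8 and C9 are spectators. The step needs ring opening to outrun aromatisation by loss of silanol or water, which is why the thermal stage is run with an acid scavenger and the desilylation with an aprotic fluoride source; the closing amine treatment is there to gather the protonation tautomers in the conjugated dienone 9.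

Step 5
Reactants: 9 ethyl (1Z,3E,8R,9S)-9-(2-tert-butoxy-2-oxoethyl)-4-(methoxycarbonyl)-9-methyl-5-oxocyclodeca-1,3-diene-8-carboxylate
Product: 10 ethyl (1Z,3E,8R,9S)-9-(2-tert-butoxy-2-oxoethyl)-4-(methoxycarbonyl)-9-methyl-5-methylidenecyclodeca-1,3-diene-8-carboxylate
Conditions: Zn, CH2Br2, TiCl4, THF/CH2Cl2, 0 °C → rt
Reagents that add atoms: dibromomethane, BrCBr
Why: Takai–Lombardo methylenation; the non-basic geminal dimetallic reagent converts enolisable and conjugated ketones into methylene compounds and leaves esters alone at this temperature. C8 and the acidic dienone are never exposed to base, and C5 is the only ketone present.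

Step 6
Reactants: 10 ethyl (1Z,3E,8R,9S)-9-(2-tert-butoxy-2-oxoethyl)-4-(methoxycarbonyl)-9-methyl-5-methylidenecyclodeca-1,3-diene-8-carboxylate
Product: 12 2-[(1S,2Z,4E,10R)-10-(ethoxycarbonyl)-5-(methoxycarbonyl)-1-methyl-6-methylidenecyclodeca-2,4-dien-1-yl]acetic acid (the C12 acid; 8R,9S in target numbering), via trimethylsilyl ester 11 (not isolated)
Conditions: TMSOTf, 2,6-lutidine, CH2Cl2, 0 °C; aq. pH 5 buffer
Reagents that add atoms: none
Why: Silyl triflate-mediated cleavage of a tert-butyl ester to the silyl ester, hydrolysed on work-up, is selective over methyl and ethyl esters. The buffered, aprotic medium avoids the protic acid that could protonate the exocyclic methylene of the triene.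

Step 7
Reactants: 12 2-[(1S,2Z,4E,10R)-10-(ethoxycarbonyl)-5-(methoxycarbonyl)-1-methyl-6-methylidenecyclodeca-2,4-dien-1-yl]acetic acid; 13 3-bromofuran
Product: 17 ethyl (1Z,3E,8R,9S)-9-[2-(furan-3-yl)-2-oxoethyl]-4-(methoxycarbonyl)-9-methyl-5-methylidenecyclodeca-1,3-diene-8-carboxylate, via acid chloride 14 (not isolated), via 3-furyllithium 15 (not isolated), via 3-furylzinc bromide 16 (not isolated)
Conditions: 12, 1-chloro-N,N,2-trimethylprop-1-en-1-amine, CH2Cl2, 0 °C → rt; 13, n-BuLi, THF, −78 °C, then ZnBr2; Pd(PPh3)4 (5 mol %), THF, 0 °C → rt
Reagents that add atoms: none
Why: Negishi-type acylation; the acid chloride is made under neutral conditions and coupled with an organozinc that adds neither to esters nor to the ketone formed. 3-Furyllithium is generated by halogen–lithium exchange and transmetalated at −78 °C, before it can isomerise to the 2-lithio species.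

Step 8
Reactants: 17 ethyl (1Z,3E,8R,9S)-9-[2-(furan-3-yl)-2-oxoethyl]-4-(methoxycarbonyl)-9-methyl-5-methylidenecyclodeca-1,3-diene-8-carboxylate
Product: 18 (1Z,3E,8R,9S)-9-[2-(furan-3-yl)-2-oxoethyl]-9-methyl-5-methylidenecyclodeca-1,3-diene-4,8-dicarboxylic acid
Conditions: LiOH, THF/MeOH/H2O, rt → 45 °C; 1 M HCl to pH 3
Reagents that add atoms: lithium hydroxide, [Li+].[OH-]
Why: Saponification by acyl–oxygen cleavage; the conjugated methyl ester should go first, and its carboxylate then shields the dienoate from conjugate addition. Hydrolysis of the C17 ester should be faster than enolisation at C8, and the carboxylate once formed resists deprotonation, so C8 should keep its configuration.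

## Compound list

1 | tert-butyl acetate | CC(=O)OC(C)(C)C | starting material
2 | tert-butyl[(1-tert-butoxyethenyl)oxy]dimethylsilane | C=C(OC(C)(C)C)O[Si](C)(C)C(C)(C)C | intermediate
3 | Hagemann's ester, ethyl 2-methyl-4-oxocyclohex-2-ene-1-carboxylate (racemic) | CCOC(=O)C1CCC(=O)C=C1C | starting material
4 | racemic ethyl (1R*,2R*)-2-(2-tert-butoxy-2-oxoethyl)-4-[(tert-butyldimethylsilyl)oxy]-2-methylcyclohex-3-ene-1-carboxylate (ester cis to methyl; both enantiomers written) | CC(C)(C)[Si](C)(C)OC=1CC[C@@H](C(=O)OCC)[C@](C)(CC(=O)OC(C)(C)C)C=1.CC(C)(C)[Si](C)(C)OC=1CC[C@H](C(=O)OCC)[C@@](C)(CC(=O)OC(C)(C)C)C=1 | intermediate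
5 | ethyl (1R,2R)-2-(2-tert-butoxy-2-oxoethyl)-4-[(tert-butyldimethylsilyl)oxy]-2-methylcyclohex-3-ene-1-carboxylate (ring C1 = C8, C2 = C9, C3 = C10, C4 = C5 of the target) | CC(C)(C)[Si](C)(C)OC=1CC[C@@H](C(=O)OCC)[C@](C)(CC(=O)OC(C)(C)C)C=1 | intermediate
6 | methyl 2-oxo-2H-pyran-3-carboxylate | COC(=O)C1=CC=COC1=O | starting material
7 | bridged lactone cycloadduct, not isolated: 2-oxabicyclo[2.2.2]oct-5-en-3-one formed across C5=C10 (bonds C10–C1 and C5–C4, lactone bridge C1–O–C(=O)–C4, CO2Me on C4, OTBS on C5; 8R,9R; the four transient centres C1, C4, C5, C10 left unassigned) | COC(=O)C13C=CC(OC1=O)C2[C@@](C)(CC(=O)OC(C)(C)C)[C@H](C(=O)OCC)CCC23O[Si](C)(C)C(C)(C)C | intermediate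
8 | cis-fused silyloxy diene, not isolated: 5-silyloxycyclohexa-1,3-diene ring C1=C2–C3=C4(CO2Me)–C5(OTBS)–C10H fused to the six-membered ring carrying C8 and C9 (8R,9R; C5–O and C10–H cis, drawn for attack anti to the C9 methyl, the other cis-fused isomer converging on 9 as well) | CC(C)(C)[Si](C)(C)O[C@@]12CC[C@@H](C(=O)OCC)[C@](C)(CC(=O)OC(C)(C)C)[C@@H]1C=CC=C2C(=O)OC | intermediate
9 | ethyl (1Z,3E,8R,9S)-9-(2-tert-butoxy-2-oxoethyl)-4-(methoxycarbonyl)-9-methyl-5-oxocyclodeca-1,3-diene-8-carboxylate (target numbering; both ring double bonds cis in the ring) | O=C1CC[C@@H](C(=O)OCC)[C@](C)(CC(=O)OC(C)(C)C)C/C=C\C=C/1C(=O)OC | intermediate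
10 | ethyl (1Z,3E,8R,9S)-9-(2-tert-butoxy-2-oxoethyl)-4-(methoxycarbonyl)-9-methyl-5-methylidenecyclodeca-1,3-diene-8-carboxylate | C=C1CC[C@@H](C(=O)OCC)[C@](C)(CC(=O)OC(C)(C)C)C/C=C\C=C/1C(=O)OC | intermediate
11 | trimethylsilyl ester of acid 12, not isolated | C=C1CC[C@@H](C(=O)OCC)[C@](C)(CC(=O)O[Si](C)(C)C)C/C=C\C=C/1C(=O)OC | intermediate
12 | 2-[(1S,2Z,4E,10R)-10-(ethoxycarbonyl)-5-(methoxycarbonyl)-1-methyl-6-methylidenecyclodeca-2,4-dien-1-yl]acetic acid (C12 acid; 8R,9S in target numbering) | C=C1CC[C@@H](C(=O)OCC)[C@](C)(CC(=O)O)C/C=C\C=C/1C(=O)OC | intermediate
13 | 3-bromofuran | Brc1ccoc1 | starting material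
14 | acid chloride of 12, not isolated | C=C1CC[C@@H](C(=O)OCC)[C@](C)(CC(=O)Cl)C/C=C\C=C/1C(=O)OC | intermediate
15 | 3-furyllithium, not isolated | [Li]c1ccoc1 | intermediate
16 | 3-furylzinc bromide, not isolated | Br[Zn]c1ccoc1 | intermediate
17 | ethyl (1Z,3E,8R,9S)-9-[2-(furan-3-yl)-2-oxoethyl]-4-(methoxycarbonyl)-9-methyl-5-methylidenecyclodeca-1,3-diene-8-carboxylate | C=C1CC[C@@H](C(=O)OCC)[C@](C)(CC(=O)c2ccoc2)C/C=C\C=C/1C(=O)OC | intermediate
18 | (1Z,3E,8R,9S)-9-[2-(furan-3-yl)-2-oxoethyl]-9-methyl-5-methylidenecyclodeca-1,3-diene-4,8-dicarboxylic acid (CNP0137484.1) | C=C1CC[C@@H](C(=O)O)[C@](C)(CC(=O)c2ccoc2)C/C=C\C=C/1C(=O)O | target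

## Step count and risk

Total: 8 steps. Longest linear sequence: 8 steps (1 → 2 → 4 → 5 → 9 → 10 → 12 → 17 → 18); 3, 6 and 13 enter as commercial materials.

**Step 4 (key step, new method).** Three things may go wrong.
- The cycloaddition may be slow, because C10 is neopentyl and C5 must bond to a fully substituted pyranone carbon. Pressure (10–15 kbar at ambient temperature) is the first remedy; this is a change of conditions, not the fallback.
- The ring may aromatise, by loss of silanol across C5–C10 during CO2 extrusion or by dehydration once the silyl group is gone, since a benzoate is the thermodynamic sink.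
- The alkoxide may fail to open, or protonation may leave the deconjugated β-keto ester tautomer or its 2H-pyran valence isomer instead of 9.

The fallback for the ring-opening half uses known photochemistry and sets out from 8, this time isolated by filtration through base-washed silica. Irradiation of 8 through Pyrex at −78 °C in THF should open the ring-fused cyclohexa-1,3-diene by the conrotatory 6π path, as ring-fused cyclohexadienes are known to give cyclodeca-1,3,5-trienes. The product is the ten-membered silyl trienol ether F1, with one terminal double bond trans. Without warming, TASF cleaves this silyl enol ether, a routine reaction, to the same trienolate, with no alkoxide stage at which water could be lost. Both terminal double bonds lose their geometry on protonation at C10, and acetic acid quench with amine equilibration returns the route at 9.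

**Step 5.** The methylene–titanium/zinc reagent may add in conjugate fashion to the doubly activated dienone or reduce it, or the hindered cross-conjugated carbonyl next to the fully substituted C4 may react too slowly. The fallback is a Peterson olefination from 9. Me3SiCH2MgCl with CeCl3 in THF at −78 °C (organocerium, 1,2-selective, inert to esters at this temperature) should give the β-hydroxysilane F2 as a mixture at C5. Syn-elimination with KN(SiMe3)2 in THF at 0 °C can then give only the exocyclic methylene, which comes back to the route at 10.

**Step 8.** Hydrolysis of the C17 ester beside the quaternary C9 may be slow enough to call for forcing base. That invites epimerisation at C8, enolisation at C11 with retro-Michael cleavage of C8–C9, and attack on the furyl ketone. The fallback moves the hydrolysis in front of the ketone synthesis and sets out from 12. LiOH at 50 °C on the ketone-free 12 gives the triacid F4. Dicyclohexylcarbodiimide in CH2Cl2 closes the six-membered anhydride between the C12 and C17 carboxyls, giving anhydride acid F5. After neutralising the C18 acid with Et3N, palladium-catalysed coupling of the anhydride with 3-furylzinc bromide 16 (Pd(PPh3)4, THF) should take place at the less hindered C12 carbonyl, a known route from cyclic anhydrides to keto acids, and arrives directly at 18.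

**Step 7.** The acid chloride 14 has α-hydrogens and sits next to a quaternary carbon, so oxidative addition is slowed while loss of HCl to a ketene and decarbonylation are not. The fallback avoids the acid chloride and the organometallic and sets out from 12. Ethanethiol with EDC·HCl and DMAP in CH2Cl2 gives the S-ethyl thioester F3. Liebeskind–Srogl coupling with furan-3-ylboronic acid (Pd2(dba)3, P(2-furyl)3, copper thiophene-2-carboxylate CuO2C(C4H3S), THF, 50 °C, no base) comes back to the route at 17.

## Further compounds

F1 | step 4 | ten-membered silyl trienol ether from photochemical opening of 8 (TBSO–C5=C4(CO2Me)–C3=C2–C1=C10; C3=C2 cis, drawn with C1=C10 trans and C6 cis to C3 across C5=C4; 8R,9R) | CC(C)(C)[Si](C)(C)O/C1=C(C(=O)OC)/C=C\C=C\[C@@](C)(CC(=O)OC(C)(C)C)[C@H](C(=O)OCC)CC1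
F2 | step 5 | β-hydroxysilane from 9: C5 carries OH and CH2SiMe3 (mixture at C5; 8R,9S) | C[Si](C)(C)CC1(O)CC[C@@H](C(=O)OCC)[C@](C)(CC(=O)OC(C)(C)C)C/C=C\C=C/1C(=O)OC
F3 | step 7 | S-ethyl thioester of acid 12 | C=C1CC[C@@H](C(=O)OCC)[C@](C)(CC(=O)SCC)C/C=C\C=C/1C(=O)OC
F4 | step 8 | triacid from 12 (C12, C17 and C18 carboxylic acids; 8R,9S) | C=C1CC[C@@H](C(=O)O)[C@](C)(CC(=O)O)C/C=C\C=C/1C(=O)O
F5 | step 8 | six-membered cyclic anhydride between the C12 and C17 carboxyls of F4, C18 acid free | C=C1CC[C@H]2C(=O)OC(=O)C[C@]2(C)C/C=C\C=C/1C(=O)O
A1 | alternative 1 | fourteen-membered allylic lactone (C17 joined through oxygen to C12; cis,cis-diene, C5 methylene and C18 silyl ether in place; geometry of C9=C11 and configuration at C12 left open) | O=C1CCCC(=C)/C(CO[Si](C)(C)C(C)(C)C)=C\C=C/CC(C)=CC(c2ccoc2)O1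
A2 | alternative 1 | ten-membered C17 acid with (E)-2-(3-furyl)vinyl group on C9 and C18 silyl ether | C=C1CC[C@@H](C(=O)O)[C@](C)(/C=C/c2ccoc2)C/C=C\C=C/1CO[Si](C)(C)C(C)(C)C
A3 | alternative 2 | acyclic enyne with terminal (Z)-diene, C4≡C5 alkyne, furyl ketone, C17 ethyl ester and C18 silyl ether | CC(C)(C)[Si](C)(C)OCC#CCC[C@@H](C(=O)OCC)[C@](C)(CC(=O)c1ccoc1)C/C=C\C=C
A4 | alternative 2 | ten-membered triene with furyl ketone, C17 ethyl ester and C18 silyl ether | C=C1CC[C@@H](C(=O)OCC)[C@](C)(CC(=O)c2ccoc2)C/C=C\C=C/1CO[Si](C)(C)C(C)(C)C
A5 | alternative 2 | ethylene | C=C
A6 | alternative 3 | eight-membered allyl β-keto ester carrying C8 and C9 (C2 labile) | O=C1CC[C@@H](C(=O)OCC)[C@](C)(CC(=O)OC(C)(C)C)CCC1C(=O)OCC=C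
A7 | alternative 3 | methyl propiolate | C#CC(=O)OC
A8 | alternative 3 | ten-membered 2-carbomethoxy enone with allyl ester on C2 | O=C1CC[C@@H](C(=O)OCC)[C@](C)(CC(=O)OC(C)(C)C)CCC(C(=O)OCC=C)/C=C\1C(=O)OC
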